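All constants were chosen freely.

Two questions order these flasks, and the first is a ratio of two rates at one moment, in which time drops out.

| flask | substrate | coupling partner | catalyst | time | remark |
|---|---|---|---|---|---|
| winter | 0.050 M | 1.20 equiv (fed, over 50 min) | 1 mol% | 1.5 h | all else is in the flask from the start; the feed brings no volume worth counting |
| dawn | 0.050 M (in portions, 4, over 50 min) | 1.20 equiv | 1 mol% | 1.5 h | first portion at the start, last at 50 min |
| dusk | 0.050 M (fed, over 50 min) | 1.20 equiv | 1 mol% | 1.5 h | all else is in the flask from the start; the feed brings no volume worth counting |
| spring | 0.050 M | 1.20 equiv | 1 mol% | 1.5 h | everything together at the start |

    substrate + coupling partner + catalyst → target + catalyst, rate k1*[substrate]*[coupling partner]*[catalyst]/(1 + ([substrate]/sat1)) (sat1 = 5.28 mM, k1 = 15200 L² mol⁻² min⁻¹)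
    substrate + target → side product (k2 = 0.452 L mol⁻¹ min⁻¹)

- in percentages every species weighs as the substrate in it: one side product counts as two
- run time (winter): 1.5 h

- the flask that comes out highest in amount of side product, in percent of the substrate charged; "all alike" if 1.5 percentage points covers them all (winter / dawn / dusk / spring / all alike)
- amount of side product at the end, in percent of the substrate charged, winter
- amount of side product at the end, in percent of the substrate charged, dawn
- amount of side product at the end, in percent of the substrate charged, dusk
- amount of side product at the end, in percent of the substrate charged, spring

First, does the side path matter at all? I divide its rate by the rate of coupling. The substrate concentration standing in front of both rates cancels and the clock goes with it, but the substrate in the saturation bracket stays, which leaves the leak ratio (an instantaneous selectivity, turned over): side events per coupling. In fractions of the charge it equals the leak constant, 0.0595, the second rate constant over the first times the catalyst concentration, multiplied by target over coupling partner, and multiplied by one plus the substrate concentration over sat. With substrate at half its charge, that last bracket is 5.73, so where target equals partner the ratio is 0.341, far above the 0.0595 it has at the same place with substrate thin. It matters, then.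

Second, which recipe sits where when the dosing runs over 50 min? Winter meters the partner, so it holds substrate high and partner low, at the upper end. Dawn and dusk dose substrate into a full partner charge, at the lower end. Spring starts with no target and passes through the middle. My order is winter, spring, then dawn and dusk together. For spring I take half of 0.341 as the mean ratio, 0.171. Each event counts double, so I commit to 29.2 %, above the forecast's figure.

The forecast names winter, with 31 % for winter, 19 % for dawn, 19.5 % for dusk and 25.5 % for spring, the harm being “worst when the coupling partner is starved by slow feeding”.

The simulation gives winter highest, at 31.3 %, with dawn 18.5 %, dusk 18.4 % and spring 25.7 %. So the forecast stands, and the same charges in winter and dusk end 13 percentage points apart.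

Is winter at rest? After 1.50 h winter holds 0.229 % of its substrate, target 68.5 % and partner 29.9 % of its own charge, so the leak ratio reads 0.116. Each event counts double, so at that ratio the remnant adds about 0.048 points, and winter after 15.0 h reads 31.4 %. Dusk, with 0.270 % of its substrate left, target 81.3 % and partner 24.6 %, has ratio 0.168, at which the remnant adds about 0.078 points, and dusk reads 18.5 % after 15.0 h.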